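Everything rests on disconnecting the lactone α-carbon C15 from the β-carbon C1. Since C15, C1 and the acetoxy carbon C14 form a 1,3-array ending in oxygen, the α-methylene-γ-butyrolactone with its neighbouring acetate is treated as a ring-opened, acyl-activated cyclopropane. The key step is a rhodium-carbenoid cyclopropanation of the (Z)-C1=C14 alkene by a 2-diazoacetoacetate on the C2 oxygen of the preformed 14-membered ring: it forms C15–C1, closing the lactone ring, and a temporary C15–C14 bond, and sets C1 and C14 from C2 by 1,3-allylic strain. Acetate then opens the cyclopropane at C14 with inversion, and the β-keto lactone enolate is methylenated with formaldehyde.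

Key step: step 13

Remark on numbering (cembrane numbering, used from compound 12 onward): ring carbons C1–C14; C1 = lactone β-carbon, C2 = lactone O-bearing carbon, C3–C4 = oxirane (methyl on C4), C7=C8 and C11=C12 = E-alkenes (methyls on C8 and C12), C13 = CH2, C14 = acetoxy carbon, C15 = lactone α-carbon, C16 = lactone carbonyl, C17 = exocyclic methylene.
Assumption: (2E,6E)-farnesyl acetate, ethynyltrimethylsilane, diketene and both enantiomers of 2-methyl-CBS-oxazaborolidine are taken as commercial.

Step 1
Reactants: 1 (2E,6E)-farnesyl acetate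
Product: 2 (2E,6E,10E)-12-hydroxy-3,7,11-trimethyldodeca-2,6,10-trien-1-yl acetate
Conditions: SeO2 (cat.), t-BuOOH, salicylic acid (cat.), CH2Cl2, rt; NaBH4 work-up for over-oxidised aldehyde
Reagents that add atoms: tert-butyl hydroperoxide, CC(C)(C)OO (terminal oxygen source; SeO2, O=[Se]=O, is the catalytic oxygen carrier)
Why: Riley allylic oxidation (ene reaction, then [2,3]-shift) should attack the E-methyl group of the terminal trisubstituted alkene and give the (E)-allylic alcohol, the acetate shielding the other allylic terminus.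

Step 2
Reactants: 2 (2E,6E,10E)-12-hydroxyfarnesyl acetate
Product: 3 (2E,6E,10E)-12-bromo-3,7,11-trimethyldodeca-2,6,10-trien-1-yl acetate
Conditions: CBr4, PPh3, CH2Cl2, 0 °C
Reagents that add atoms: carbon tetrabromide, BrC(Br)(Br)Br
Why: The Appel reaction converts the primary allylic alcohol into the bromide by SN2 displacement of the oxyphosphonium, without allylic transposition at low temperature.

Step 3
Reactants: 3 allylic bromide; 4 ethynyltrimethylsilane
Product: 5 (2E,6E,10E)-3,7,11-trimethyl-14-(trimethylsilyl)tetradeca-2,6,10-trien-13-yn-1-yl acetate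
Conditions: CuI (10 mol %), K2CO3, Bu4NCl, DMF, rt
Reagents that add atoms: none
Why: Copper-catalysed alkynylation of an allylic halide (copper acetylide substitution) should couple at the primary carbon with retention of the E-alkene to give the skipped enyne; the acetate and the C–Si bond tolerate the mild carbonate base.

Step 4
Reactants: 5 silylated enyne acetate
Product: 6 (2E,6E,10E)-3,7,11-trimethyltetradeca-2,6,10-trien-13-yn-1-ol
Conditions: K2CO3, MeOH, rt
Reagents that add atoms: none
Why: Methanolysis of the acetate and protodesilylation of the alkynylsilane proceed together under carbonate in methanol, conditions too mild to isomerise the skipped enyne.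

Step 5
Reactants: 6 enyne alcohol
Product: 7 (2E,6E,10E)-14-iodo-3,7,11-trimethyltetradeca-2,6,10-trien-13-yn-1-ol
Conditions: N-iodosuccinimide, AgNO3 (10 mol %), acetone, rt, dark
Reagents that add atoms: N-iodosuccinimide, O=C1CCC(=O)N1I
Why: Silver-catalysed electrophilic iodination of the terminal alkyne (through the silver acetylide) gives the 1-iodoalkyne much faster than the trisubstituted alkenes or the alcohol can react.

Step 6
Reactants: 7 iodoalkyne alcohol
Product: 8 (2E,6E,10E)-14-iodo-3,7,11-trimethyltetradeca-2,6,10-trien-13-ynal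
Conditions: MnO2, CH2Cl2, rt
Reagents that add atoms: none
Why: MnO2 oxidises the allylic alcohol chemoselectively to the (E)-enal without isomerising the double bond or touching the iodoalkyne.

Step 7
Reactants: 8 iodoalkynal
Product: 9 rac-(5E,9E,13E)-5,9,13-trimethylcyclotetradeca-5,9,13-trien-2-yn-1-ol
Conditions: CrCl2 (6 equiv), NiCl2 (1 mol %), THF, high dilution (0.003 M), slow addition, rt
Reagents that add atoms: none
Why: Nozaki–Hiyama–Kishi reaction: the alkynylchromium formed by insertion of divalent chromium into the C–I bond adds 1,2 to the enal without enolising it and closes the 14-membered ring; the new carbinol is racemic and is reset in steps 8 and 9.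

Step 8
Reactants: 9 racemic macrocyclic propargylic alcohol
Product: 10 (5E,9E,13E)-5,9,13-trimethylcyclotetradeca-5,9,13-trien-2-yn-1-one
Conditions: Dess–Martin periodinane, NaHCO3, CH2Cl2, 0 °C to rt
Reagents that add atoms: none
Why: Dess–Martin oxidation of the doubly activated (allylic and propargylic) alcohol gives the cross-conjugated ynone under neutral conditions, erasing the uncontrolled stereocentre.

Step 9
Reactants: 10 macrocyclic ynone
Product: 11 (1R,5E,9E,13E)-5,9,13-trimethylcyclotetradeca-5,9,13-trien-2-yn-1-ol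
Conditions: (R)-2-methyl-CBS-oxazaborolidine (1 equiv), catecholborane, toluene, −78 °C
Reagents that add atoms: none
Why: Corey–Bakshi–Shibata reduction: with the slim alkynyl group as the small and the β,β-disubstituted alkenyl group as the large substituent, the (R)-oxazaborolidine should deliver hydride to the face that gives the (R)-carbinol, and catecholborane at low temperature reduces only the carbonyl.

Step 10
Reactants: 11 (R)-propargylic alcohol
Product: 12 (2S,3R,4R,7E,11E)-3,4-epoxy-4,8,12-trimethylcyclotetradeca-7,11-dien-1(14)-yn-2-ol (alkyne C1≡C14)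
Conditions: VO(acac)2 (5 mol %), t-BuOOH, CH2Cl2, 0 °C
Reagents that add atoms: tert-butyl hydroperoxide, CC(C)(C)OO
Why: Hydroxyl-directed vanadium-catalysed epoxidation touches only the allylic C3=C4 alkene (alkyne and remote alkenes are inert); 1,3-allylic strain between the C4 methyl group, which is cis to C2, and the C2 substituents keeps H2 in the alkene plane, so oxygen is delivered from the hydroxyl face and the threo (2S,3R,4R) epoxy alcohol should predominate.

Step 11
Reactants: 12 epoxy alkynol
Product: 13 (1Z,2S,3R,4R,7E,11E)-3,4-epoxy-4,8,12-trimethylcyclotetradeca-1(14),7,11-trien-2-ol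
Conditions: H2 (1 atm), Pd on CaCO3 poisoned with Pb(OAc)2 (Lindlar catalyst), quinoline, EtOAc, rt
Reagents that add atoms: none
Why: Lindlar semi-hydrogenation adds H2 syn to the alkyne to give the (Z)-C1=C14 alkene, leaving the trisubstituted alkenes and the oxirane untouched.

Step 12
Reactants: 13 (Z)-allylic epoxy alcohol; 14 diketene
Product: 16 (1Z,2S,3R,4R,7E,11E)-3,4-epoxy-4,8,12-trimethylcyclotetradeca-1(14),7,11-trien-2-yl 2-diazo-3-oxobutanoate, via acetoacetate ester 15 (not isolated)
Conditions: diketene, DMAP (cat.), Et3N, THF, 0 °C to rt; then 4-acetamidobenzenesulfonyl azide, Et3N, MeCN, rt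
Reagents that add atoms: 4-acetamidobenzenesulfonyl azide, CC(=O)Nc1ccc(cc1)S(=O)(=O)N=[N+]=[N-]
Why: DMAP-catalysed ring-opening acylation by diketene gives the acetoacetate, whose active methylene undergoes Regitz diazo transfer under amine base, both at the C2 oxygen with no change at any stereocentre.

Step 13
Reactants: 16 (Z)-allylic 2-diazoacetoacetate
Product: 17 cyclopropane-fused keto lactone (1S,2S,3R,4R,14R,15R,7E,11E): a 1-acetyl-3-oxabicyclo[3.1.0]hexan-2-one unit in which C15 is bonded to C1 and C14 and the lactone runs C15–C16(=O)–O–C2, fused to the 14-membered ring; C3 anti to the cyclopropane, C13 endo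
Conditions: Rh2(OAc)4 (2 mol %), CH2Cl2, 40 °C, slow addition of 16
Reagents that add atoms: none
Why: Rh2(OAc)4 decomposes the diazo-β-keto ester to an electrophilic rhodium carbenoid that adds in one concerted, suprafacial [2+1] step to the only alkene within reach of the three-atom ester tether, the (Z)-C1=C14 bond, forming C15–C1 and C15–C14 together. The closest known reaction type is the rhodium- or copper-catalysed intramolecular cyclopropanation of allylic diazoacetoacetates and diazomalonates to 1-acyl-3-oxabicyclo[3.1.0]hexan-2-ones. The five-membered lactone ring closes through the C15–C1 bond in a 5-exo sense (C14 exocyclic to it), and the temporary three-membered ring closes through C15–C14 in the same event. C1 is controlled by C2: 1,3-allylic strain across the Z-alkene holds H2 in the alkene plane facing C13, so O2 with the carbenoid sits on one face and C3 on the other, which gives the 1,2-trans lactone; C14 follows from stereospecific syn addition to the Z-alkene (C13 endo), and C15 is fixed by the obligatory cis ring fusion. The step needs chemoselectivity for C1=C14 over the C7=C8 and C11=C12 alkenes, the oxirane oxygen and C–H bonds; this is secured by the five-membered transition state available only to C1=C14 and by having turned the competing allylic C3=C4 alkene into the oxirane in step 10.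

Step 14
Reactants: 17 cyclopropane-fused keto lactone
Product: 20 (1R,2S,3R,4R,14S,7E,11E)-14-acetoxy-3,4-epoxycembra-7,11,15(17)-trien-16,2-olide (CNP0294029.1), via acetoxy keto-lactone enolate 18 (not isolated), via formaldehyde aldol adduct 19 (not isolated)
Conditions: CsOAc (3 equiv), DMSO, 70 °C; then paraformaldehyde, 70 °C
Reagents that add atoms: cesium acetate, CC(=O)[O-].[Cs+]; paraformaldehyde (formaldehyde), C=O
Why: Acetate attacks C14 from the side opposite C15 (homoconjugate, SN2-type opening of a doubly acyl-activated cyclopropane, with inversion, the exocyclic C15–C14 bond being the one aligned with both carbonyl π systems), which sets (14S)-OAc and releases the cesium β-keto lactone enolate 18, whose aldol adduct 19 with formaldehyde undergoes deacylative methylenation (acetyl transfer from C15 to the new oxygen by retro-Claisen cleavage, then E1cB loss of acetate) to give the α-methylene lactone without touching C1 or C2.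

Compound list
1 | (2E,6E)-farnesyl acetate | CC(=O)OC/C=C(\C)CC/C=C(\C)CCC=C(C)C | starting material
2 | (2E,6E,10E)-12-hydroxy-3,7,11-trimethyldodeca-2,6,10-trien-1-yl acetate | CC(=O)OC/C=C(\C)CC/C=C(\C)CC/C=C(\C)CO | intermediate
3 | (2E,6E,10E)-12-bromo-3,7,11-trimethyldodeca-2,6,10-trien-1-yl acetate | CC(=O)OC/C=C(\C)CC/C=C(\C)CC/C=C(\C)CBr | intermediate
4 | ethynyltrimethylsilane | C#C[Si](C)(C)C | starting material
5 | (2E,6E,10E)-3,7,11-trimethyl-14-(trimethylsilyl)tetradeca-2,6,10-trien-13-yn-1-yl acetate | CC(=O)OC/C=C(\C)CC/C=C(\C)CC/C=C(\C)CC#C[Si](C)(C)C | intermediate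
6 | (2E,6E,10E)-3,7,11-trimethyltetradeca-2,6,10-trien-13-yn-1-ol | OC/C=C(\C)CC/C=C(\C)CC/C=C(\C)CC#C | intermediate
7 | (2E,6E,10E)-14-iodo-3,7,11-trimethyltetradeca-2,6,10-trien-13-yn-1-ol | OC/C=C(\C)CC/C=C(\C)CC/C=C(\C)CC#CI | intermediate
8 | (2E,6E,10E)-14-iodo-3,7,11-trimethyltetradeca-2,6,10-trien-13-ynal | O=C/C=C(\C)CC/C=C(\C)CC/C=C(\C)CC#CI | intermediate
9 | rac-(5E,9E,13E)-5,9,13-trimethylcyclotetradeca-5,9,13-trien-2-yn-1-ol | OC1C#CC/C(C)=C/CC/C(C)=C/CC/C(C)=C/1 | intermediate
10 | (5E,9E,13E)-5,9,13-trimethylcyclotetradeca-5,9,13-trien-2-yn-1-one | O=C1C#CC/C(C)=C/CC/C(C)=C/CC/C(C)=C/1 | intermediate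
11 | (1R,5E,9E,13E)-5,9,13-trimethylcyclotetradeca-5,9,13-trien-2-yn-1-ol | O[C@H]1C#CC/C(C)=C/CC/C(C)=C/CC/C(C)=C/1 | intermediate
12 | (2S,3R,4R,7E,11E)-3,4-epoxy-4,8,12-trimethylcyclotetradeca-7,11-dien-1(14)-yn-2-ol | O[C@H]1C#CC/C(C)=C/CC/C(C)=C/CC[C@@]2(C)O[C@H]12 | intermediate
13 | (1Z,2S,3R,4R,7E,11E)-3,4-epoxy-4,8,12-trimethylcyclotetradeca-1(14),7,11-trien-2-ol | O[C@H]1/C=C\C/C(C)=C/CC/C(C)=C/CC[C@@]2(C)O[C@H]12 | intermediate
14 | diketene (4-methyleneoxetan-2-one) | C=C1CC(=O)O1 | starting material
15 | 3-oxobutanoate (acetoacetate) ester of 13 at O2 | CC(=O)CC(=O)O[C@H]1/C=C\C/C(C)=C/CC/C(C)=C/CC[C@@]2(C)O[C@H]12 | intermediate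
16 | 2-diazo-3-oxobutanoate ester of 13 at O2 | CC(=O)C(=[N+]=[N-])C(=O)O[C@H]1/C=C\C/C(C)=C/CC/C(C)=C/CC[C@@]2(C)O[C@H]12 | intermediate
17 | (1S,2S,3R,4R,14R,15R)-15-acetyl cyclopropane-fused lactone (C15 bonded to C1 and C14; 16,2-olide; 3,4-epoxide; 7E,11E) | CC(=O)[C@]12C(=O)O[C@H]3[C@H]1[C@H]2C/C(C)=C/CC/C(C)=C/CC[C@@]1(C)O[C@H]31 | intermediate
18 | (1R,2S,3R,4R,14S)-14-acetoxy-15-acetyl-3,4-epoxycembra-7,11-dien-16,2-olide skeleton without C17 (formed as its cesium enolate; C15 not defined) | CC(=O)C1C(=O)O[C@H]2[C@H]1[C@@H](OC(C)=O)C/C(C)=C/CC/C(C)=C/CC[C@@]1(C)O[C@H]21 | intermediate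
19 | 15-acetyl-15-(hydroxymethyl) aldol adduct of 18 (formed as its alkoxide; C15 not defined) | CC(=O)C1(CO)C(=O)O[C@H]2[C@H]1[C@@H](OC(C)=O)C/C(C)=C/CC/C(C)=C/CC[C@@]1(C)O[C@H]21 | intermediate
20 | (1R,2S,3R,4R,14S,7E,11E)-14-acetoxy-3,4-epoxycembra-7,11,15(17)-trien-16,2-olide (CNP0294029.1) | C=C1C(=O)O[C@H]2[C@H]1[C@@H](OC(C)=O)C/C(C)=C/CC/C(C)=C/CC[C@@]1(C)O[C@H]21 | target

Total step count: 14. Longest linear sequence: 14 steps (from 1).

Steps most likely to fail

1. Step 14. Acetate may be too weak a nucleophile for the secondary cyclopropane carbon C14, so that ring opening is slow, or it may attack the oxirane, or the acyl transfer may stall. Fallback: deliver the C14 oxygen by double inversion on the E-configured series. This sets out from 12 and comes back at 18, which is methylenated as in step 14 to give 20. CrSO4 in aqueous DMF reduces the propargylic alkyne of 12 to the (E)-allylic alcohol F1. Diketene/DMAP, then 4-acetamidobenzenesulfonyl azide/Et3N, give the diazoacetoacetate F2. Rh2(OAc)4 gives the C14-epimeric cyclopropane F3; facial control by C2 is expected to be weaker here because the 1,3-allylic strain is absent. NaI with one equivalent of AcOH in acetone opens F3 at C14 with inversion to the (14R)-iodo keto lactone F4. CsOAc in DMSO then displaces iodide with a second inversion to give 18.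

2. Step 13. The carbenoid may be captured by the neighbouring oxirane oxygen (ylide formation and deoxygenation) or insert into a C–H bond instead of adding to C1=C14.

3. Step 10. Facial selectivity of the directed epoxidation may be poor inside the macrocycle, because the slim alkynyl substituent exerts little 1,3-allylic strain. Fallback: set the oxirane by reagent control before ring closure and the carbinol afterwards. This sets out from 7 and comes back at 12. Sharpless asymmetric epoxidation of 7 (Ti(OiPr)4, D-(−)-diethyl tartrate, t-BuOOH, 4 Å sieves, −20 °C) gives the (2R,3R)-epoxy alcohol F5. Dess–Martin oxidation gives the epoxy aldehyde F6. Nozaki–Hiyama–Kishi closure (CrCl2, NiCl2, THF, high dilution) gives the macrocyclic epoxy alkynol as a mixture of C2 epimers F7. Dess–Martin oxidation gives the epoxy ynone F8. Reduction with (R)-2-methyl-CBS-oxazaborolidine and catecholborane (alkynyl small, oxiranyl large) gives 12.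

Further compounds
F1 | step 14 | (1E,2S,3R,4R,7E,11E)-3,4-epoxy-4,8,12-trimethylcyclotetradeca-1(14),7,11-trien-2-ol | O[C@H]1/C=C/C/C(C)=C/CC/C(C)=C/CC[C@@]2(C)O[C@H]12
F2 | step 14 | 2-diazo-3-oxobutanoate ester of F1 at O2 | CC(=O)C(=[N+]=[N-])C(=O)O[C@H]1/C=C/C/C(C)=C/CC/C(C)=C/CC[C@@]2(C)O[C@H]12
F3 | step 14 | C14 epimer of cyclopropane-fused keto lactone 17 | CC(=O)[C@]12C(=O)O[C@H]3[C@H]1[C@@H]2C/C(C)=C/CC/C(C)=C/CC[C@@]1(C)O[C@H]31
F4 | step 14 | (14R)-14-iodo-15-acetyl keto lactone (iodo analogue of 18, inverted at C14) | CC(=O)C1C(=O)O[C@H]2[C@H]1[C@H](I)C/C(C)=C/CC/C(C)=C/CC[C@@]1(C)O[C@H]21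
F5 | step 10 | [(2R,3R)-3-[(3E,7E)-11-iodo-4,8-dimethylundeca-3,7-dien-10-yn-1-yl]-3-methyloxiran-2-yl]methanol | OC[C@H]1O[C@]1(C)CC/C=C(\C)CC/C=C(\C)CC#CI
F6 | step 10 | (2S,3R)-3-[(3E,7E)-11-iodo-4,8-dimethylundeca-3,7-dien-10-yn-1-yl]-3-methyloxirane-2-carbaldehyde | O=C[C@H]1O[C@]1(C)CC/C=C(\C)CC/C=C(\C)CC#CI
F7 | step 10 | (3R,4R,7E,11E)-3,4-epoxy-4,8,12-trimethylcyclotetradeca-7,11-dien-1(14)-yn-2-ol, mixture of C2 epimers | OC1C#CC/C(C)=C/CC/C(C)=C/CC[C@@]2(C)O[C@H]12
F8 | step 10 | (3S,4R,7E,11E)-3,4-epoxy-4,8,12-trimethylcyclotetradeca-7,11-dien-1(14)-yn-2-one | O=C1C#CC/C(C)=C/CC/C(C)=C/CC[C@@]2(C)O[C@H]12
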